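Assumption: the target has no stereocentre and is achiral, so "single enantiomer" is taken to mean the single (E)-alkene isomer drawn (/C=C/ = trans).

## Retrosynthetic overview
1. The last step is global desilylation, so the target comes from tris-TBS ether 12. The OMe/OH difference between the two rings is bought in the starting phenols.
2. Key strategy: the C8=C9 alkene is never constructed. Both flanking C(sp2)–C(sp3) bonds (C7–C8 and C9–C10) are cut instead, which leaves (E)-1,2-dichloroethene as a geometry-defined C2 linchpin plus two alkyl Grignard reagents.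
3. Order of coupling: first a self-limiting Pd mono-alkylation of the dichloride with the C5-resorcinol arm, then an Fe-catalysed alkylation of the resulting (E)-alkenyl chloride with the C7 arm. Both proceed with retention.
4. Each arm is made from ArMgBr and an α,ω-dibromoalkane under Cu catalysis, starting from the silylated bromophenols.
5. No ring is formed, because both arenes are purchased. The only stereoelement is the E alkene, and it is imported from compound 10.

## Route

**Step 1**
Reactants: 1, 3-bromo-5-methoxyphenol
Product: 3... numbered 2, (3-bromo-5-methoxyphenoxy)(tert-butyl)dimethylsilane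
Conditions: TBSCl (1.2 equiv), imidazole (2.5 equiv), DMF, rt, 3 h
Reagents that add atoms: tert-butyldimethylsilyl chloride, CC(C)(C)[Si](C)(C)Cl
Why: Standard phenol O-silylation (imidazole-promoted silyl ether formation) masks the only acidic proton so the aryl bromide can later be turned into a Grignard reagent.

**Step 2**
Reactants: 2, (3-bromo-5-methoxyphenoxy)(tert-butyl)dimethylsilane; 3, 1,7-dibromoheptane
Product: 4, [3-(7-bromoheptyl)-5-methoxyphenoxy](tert-butyl)dimethylsilane
Conditions: (i) 2, Mg, LiCl, THF, rt; (ii) slow inverse addition to 3 (3 equiv), Li2CuCl4 (5 mol %), THF, 0 °C → rt; excess 3 removed by distillation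
Reagents that add atoms: none (all heavy atoms come from 2 and 3)
Why: In this Kochi-type Cu-catalysed Grignard/primary alkyl bromide cross-coupling, inverse addition into excess dibromide limits substitution to one terminus, and ArOMe and ArOTBS (meta to Mg, so no silyl migration) are inert.

**Step 3**
Reactants: 5, 5-bromobenzene-1,3-diol (5-bromoresorcinol)
Product: 6, 1-bromo-3,5-bis(tert-butyldimethylsilyloxy)benzene
Conditions: TBSCl (2.4 equiv), imidazole (5 equiv), DMF, rt, 4 h
Reagents that add atoms: tert-butyldimethylsilyl chloride (2 equiv incorporated), CC(C)(C)[Si](C)(C)Cl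
Why: Double phenol O-silylation uses the same protecting group as in 2, so one fluoride step frees all three phenols at the end.

**Step 4**
Reactants: 6, 1-bromo-3,5-bis(TBSO)benzene; 7, 1,5-dibromopentane
Product: 8, 1-(5-bromopentyl)-3,5-bis(tert-butyldimethylsilyloxy)benzene
Conditions: (i) 6, Mg, LiCl, THF, rt; (ii) slow inverse addition to 7 (3 equiv), Li2CuCl4 (5 mol %), THF, 0 °C → rt; excess 7 removed by distillation
Reagents that add atoms: none (all heavy atoms come from 6 and 7)
Why: This is the same Kochi-type Cu-catalysed aryl Grignard/alkyl bromide coupling as step 2, with mono-substitution enforced by stoichiometry and order of addition.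

**Step 5 (key step, part 1)**
Reactants: 8, 1-(5-bromopentyl)-3,5-bis(TBSO)benzene; 9, (E)-1,2-dichloroethene
Product: 10, 5-[(E)-7-chlorohept-6-en-1-yl]-1,3-bis(tert-butyldimethylsilyloxy)benzene
Conditions: (i) 8, Mg (BrCH2CH2Br-activated), THF, 35 °C; (ii) add over 1 h to 9 (5 equiv), Pd(PPh3)4 (5 mol %), THF, 20 °C, 12 h; excess 9 (bp 48 °C) evaporated
Reagents that add atoms: none (all heavy atoms come from 8 and 9)
Why: In this Kumada–Corriu mono-alkylation of a 1,2-dihaloalkene, Pd(0) inserts into the activated C–Cl bond of 9 but not into the more electron-rich mono-chloroalkene product, so coupling stops after one substitution, and stereoretentive oxidative addition and reductive elimination transfer the E geometry of 9 unchanged (the E isomer is also the one slow to dehydrochlorinate).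

**Step 6 (key step, part 2)**
Reactants: 4, [3-(7-bromoheptyl)-5-methoxyphenoxy]TBS; 10, (E)-alkenyl chloride
Product: 11, (E)-1-[3-(tert-butyldimethylsilyloxy)-5-methoxyphenyl]-14-[3,5-bis(tert-butyldimethylsilyloxy)phenyl]tetradec-8-ene (C1 is the methoxyaryl end)
Conditions: (i) 4 (1.4 equiv), Mg, THF, 35 °C; (ii) add over 20 min to 10 (1.0 equiv), Fe(acac)3 (5 mol %), THF/NMP (about 9 equiv NMP), 0 °C, 30 min
Reagents that add atoms: none (all heavy atoms come from 4 and 10)
Why: This iron-catalysed alkenyl chloride/alkyl Grignard cross-coupling (Kochi–Cahiez type) is complete in minutes at 0 °C, outruns β-hydride elimination, leaves aryl methyl and silyl ethers untouched, and retains alkene geometry, so (E)-10 gives (E)-11.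

**Step 7**
Reactants: 11, tris-TBS ether
Product: 12, 5-[(E)-14-(3-hydroxy-5-methoxyphenyl)tetradec-6-en-1-yl]benzene-1,3-diol
Conditions: TBAF (3.6 equiv), AcOH (3.6 equiv), THF, 0 °C → rt, 1 h, under Ar
Reagents that add atoms: none (only H is gained)
Why: Buffered fluoride-mediated desilylation removes all three aryl TBS groups at once, while the methyl ether and the isolated E alkene are inert and the buffering prevents air oxidation of the resorcinolate.

Quality control: E purity can be checked by 13C NMR (allylic CH2 near 32.6 ppm for E, near 27 ppm for Z) and IR (965 cm⁻¹). Any trace of Z isomer can be removed on AgNO3-silica at the stage of 11.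

## Compound list
1 | 3-bromo-5-methoxyphenol | COc1cc(O)cc(Br)c1 | starting material
2 | (3-bromo-5-methoxyphenoxy)(tert-butyl)dimethylsilane | COc1cc(Br)cc(O[Si](C)(C)C(C)(C)C)c1 | intermediate
3 | 1,7-dibromoheptane | BrCCCCCCCBr | starting material
4 | [3-(7-bromoheptyl)-5-methoxyphenoxy](tert-butyl)dimethylsilane | COc1cc(CCCCCCCBr)cc(O[Si](C)(C)C(C)(C)C)c1 | intermediate
5 | 5-bromobenzene-1,3-diol | Oc1cc(O)cc(Br)c1 | starting material
6 | 1-bromo-3,5-bis(tert-butyldimethylsilyloxy)benzene | CC(C)(C)[Si](C)(C)Oc1cc(Br)cc(O[Si](C)(C)C(C)(C)C)c1 | intermediate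
7 | 1,5-dibromopentane | BrCCCCCBr | starting material
8 | 1-(5-bromopentyl)-3,5-bis(tert-butyldimethylsilyloxy)benzene | CC(C)(C)[Si](C)(C)Oc1cc(CCCCCBr)cc(O[Si](C)(C)C(C)(C)C)c1 | intermediate
9 | (E)-1,2-dichloroethene | Cl/C=C/Cl | starting material
10 | 5-[(E)-7-chlorohept-6-en-1-yl]-1,3-bis(tert-butyldimethylsilyloxy)benzene | Cl/C=C/CCCCCc1cc(O[Si](C)(C)C(C)(C)C)cc(O[Si](C)(C)C(C)(C)C)c1 | intermediate
11 | (E)-1-[3-(TBSO)-5-methoxyphenyl]-14-[3,5-bis(TBSO)phenyl]tetradec-8-ene | COc1cc(O[Si](C)(C)C(C)(C)C)cc(CCCCCCC/C=C/CCCCCc2cc(O[Si](C)(C)C(C)(C)C)cc(O[Si](C)(C)C(C)(C)C)c2)c1 | intermediate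
12 | 5-[(E)-14-(3-hydroxy-5-methoxyphenyl)tetradec-6-en-1-yl]benzene-1,3-diol | COc1cc(O)cc(CCCCCCC/C=C/CCCCCc2cc(O)cc(O)c2)c1 | target

## Summary
Total step count: 7.
Longest linear sequence: 5 (steps 3 → 4 → 5 → 6 → 7).

Three steps most likely to fail, each with one fallback:
1. **Step 5, mono-alkylation of (E)-dichloroethene.** The risks are β-hydride elimination, double coupling and loss of HCl.
   Fallback: give up the C2 linchpin for this arm. Displace the bromide of 8 with lithium acetylide·ethylenediamine to give the terminal alkyne. Then carry out syn-hydrozirconation (Cp2Zr(H)Cl) and an I2 quench to obtain the (E)-alkenyl iodide, which takes the place of 10 in step 6.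
2. **Step 6, Fe-catalysed sp2–sp3 coupling.** The risks are Grignard homocoupling, reduction of the chloride and slight E/Z erosion.
   Fallback: reverse the polarity of the union. Hydrozirconate the terminal alkyne derived from 8 and couple the (E)-alkenylzirconocene directly with alkyl bromide 4 in a Pd-catalysed Negishi-type alkyl-electrophile coupling. The geometry is then set by syn-hydrometalation.
3. **Steps 4 and 2, aryl Grignard plus α,ω-dibromide.** The risks are sluggish aryl–alkyl coupling and double arylation.
   Fallback: build the arms by Sonogashira coupling of 6 or 2 with pent-4-yn-1-ol or hept-6-yn-1-ol. Fully hydrogenate the alkyne (no alkene is present yet), then convert the alcohol to bromide 8 or 4 by Appel bromination.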